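**The decision.** I had 3 questions to answer before choosing between two baths for one charge.

- the flask that comes out highest in amount of target, in percent of the starting material charged, or "all alike" when all lie within 1.5 percentage points (noon / summer / all alike)
- target at the end, in percent of the starting material charged, noon
- target at the end, in percent of the starting material charged, summer

all flasks: starting material 0.40 M
- birch: partner 0.90 equiv; protic impurity 8 mM; temperature 24 °C; run made earlier
- elm: partner 1.4 equiv; protic impurity 8 mM; temperature 32 °C; run made earlier
- noon: partner 1.80 equiv; protic impurity 8.00 mM; temperature 20 °C; time 2.0 min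
- summer: partner 1.80 equiv; protic impurity 8.00 mM; temperature 35 °C; time 2.0 min

- birch (time / s: target / %, starting material / %): 10.0: 11.4, 57.7; 20.0: 16.9, 41.8; 30.0: 20.1, 33.4; 50.0: 22.9, 23.6; 80.0: 24.2, 17.9; 90.0: 23.9, 16.5; 120: 25.2, 14.4
- elm (time / s: target / %, starting material / %): 10.0: 22.1, 24.9; 12.0: 23.6, 20.8; 15.0: 25.4, 14.9; 30.0: 27.1, 4.9; 40.0: 28.8, 1.8; 50.0: 29.3, 1.3; 60.0: 28.6, 0.7

(scatter of a reading: 0.5 percentage points)

- the numbers in the tables scatter with a standard deviation of 0.5 percentage points

**Reading s.** Elm at 50.0 s gave s = 29.7%, s being the selectivity, target formed per starting material consumed. Birch, in a cooler bath, gave 29.4% at 120 s. Their gap of 0.25 points lay below the scatter of 0.5 points, so I read no temperature effect on s from these two runs.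

**Reaching conversion.** With s held at that reading, target is s times conversion, so my decision hung on conversion. Over its first 10.0 s, birch lost starting material at a first-order rate λ = 0.0550 /s. Noon had twice birch's partner in a cooler bath, and I took the two changes together to leave λ standing. On that assumption I reckoned 0.136% of the starting material left after 2.0 min, and my reckoning for noon was 29.6%. For summer, taken as fully converted, it was s itself. That gap lay within 1.5 points, so I chose to keep the partner charge and to spend nothing on heat.

**The forecast.** It gave 29.5% for noon, 29.4% for summer and all alike, holding that “the competing path has the same orders and nearly the same activation energy”. My noon figure stood 0.10 points above its figure.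

**The result.** Noon gave 29.7% and summer 29.3%: all alike.

    starting material + partner → target (k = 0.0431 /M/s, Ea = 59.0 kJ/mol)
    starting material + protic impurity → quenched substrate (k = 1.23 /M/s, Ea = 47.0 kJ/mol)
    starting material + partner → second isomer (k = 0.0280 /M/s, Ea = 41.0 kJ/mol)
    starting material + partner → isomer of the product (k = 0.0710 /M/s, Ea = 66.0 kJ/mol)
    (constants at 20 °C)

**Opposing pulls.** For noon, s times the conversion of 99.8% gave 29.6%. Summer held 29.3% and not 67.4% of target, mainly because of the step to the isomer of the product. Summer minus noon was −0.4 points; taking away a part of what temperature did, its action on the step to the isomer of the product, gave 20 points, and taking away another part, its action on the step to target, gave −18 points. Carried to a neighbour like summer but with 0.720 equiv of partner and 26.1% of starting material at the end, s gave 21.9% of target, and that flask held 21.5%.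

The runs come from a simulation for substances that don't exist, noise included.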